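The readings were generated by integration for substances that don't exist, and the scatter is random.

Charged with twice the reagent in the second phase, and with more substrate too, the west run closes at a target-to-substrate ratio of 0.320, where the north run closes at 0.234, both read at 2.50 min.

| flask | substrate | reagent in the second phase | remark | time | volume of the second phase over the first |
|---|---|---|---|---|---|
| north | 0.28 M | 0.25 M | run made earlier |  |  |
| south-east | 0.28 M | 0.38 M | run made earlier |  |  |
| west | 0.42 M | 0.504 M | run made earlier |  |  |
| flask | 0.28 M | 0.504 M |  | 4.0 min | 0.25 |

- north (time / min: target / %, substrate / %): 0.667: 8.0, 88.5; 1.33: 15.6, 81.7; 2.00: 19.7, 80.6; 2.50: 19.0, 81.2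
- south-east (time / min: target / %, substrate / %): 0.667: 16.8, 85.1; 1.33: 22.1, 77.3; 2.00: 23.3, 77.7; 2.50: 23.8, 79.3
- west (time / min: target / %, substrate / %): 0.200: 6.0, 95.6; 0.417: 13.0, 88.6; 1.00: 21.2, 77.6; 2.50: 24.9, 77.8

(scatter of a reading: 1 percentage point)

- in the second phase: reagent in the second phase; everything else is in the first
- charges count per volume of the first phase; a concentration in a rate is the amount of a species over the volume of its own phase; every rate counts per litre of the first phase
- what may be going on: substrate + reagent in the reaction phase <-> target; reagent in the reaction phase <-> reagent in the second phase; 2 reagent in the reaction phase -> self-condensation product
- the earlier runs hold the two phases in the same ratio of volumes as the flask asked about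

1. the target standing at 4.0 min, as a percentage of the substrate charged
2. the change that raises the amount of target at 4.0 min, in percent of the substrate charged most ("none" if none brings more than 2 percentage points) (dusk / spring / none)
3. amount of target at 4.0 min, in percent of the substrate charged, after spring

- dusk: doubling the transfer coefficient of the reagent in the second phase, all else as stated
- spring: doubling the amount of reagent in the second phase, all else as stated

Watch the west run in slow motion, since it holds the flask's reagent charge. In the first instants, up to 0.417 min, target climbs by 0.312 /min of the substrate charged. By the middle, at 1.00 min, it stands at 21.2 %. From there to 2.50 min it gains 0.0247 /min, while substrate reads 77.6 % and then 77.8 %, a move within the scatter of 1 percentage point. So the end of the west run is better described by a ratio than by a rate, and you should compare ratios.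

Dividing the west ratio by the north ratio gives 1.37, a reading that carries the scatter: this is the doubling gain, the factor by which one doubling of the reagent charge multiplies the target-to-substrate ratio. My own reckoning takes the west ratio for the flask, betting, as the gain already does, that the difference in substrate charge matters little. That gives 24.2 % target, and one doubling gain more gives 30.4 % after spring. But the flask is asked at 4.0 min, past the last reading at 2.50 min. If the ratio drifts there, I trust the gain more than the ratio, since a drift shared by both flasks divides out.

The forecast says “The target plateaus quickly” and gives 25.5 %, with spring as the best change and 33 % after it. Both numbers stand above mine.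

The flask gives 20.9 % at 4.0 min, and spring raises that by 4.9 points to 25.8 %, while dusk changes it by −1.8 points.

    substrate + reagent in the reaction phase ⇌ target (K = 7.40 /M, k = 0.0580 /M/s)
    reagent in the reaction phase ⇌ reagent in the second phase, rate k2*([reagent in the reaction phase] - [reagent in the second phase]/K2) per volume of the first phase (partition coefficient = 3.10, kL = 0.0300 /s)
    2 reagent in the reaction phase → self-condensation product (k = 0.220 /M/s)

Target in the flask stood at 25.8 % at 2.00 min and has fallen since. The amount at 4.0 min is held down by self-condensation, which takes reagent from the reaction phase, together with target falling back to substrate: without the first the flask holds 58.2 %, without the second 48.2 %. So the flask's ratio at 4.0 min is 0.264, yet the doubling gain still serves: multiplied by it, that ratio gives 26.6 % target for spring, against the 25.8 % that spring gave.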